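**Plan**

1. Locants: cyclopentane C1 (CHOH), C2 (quaternary C–CH3), C3 (CMe2), C4 (CHBr), C5; cyclohexane C1′ (carbinol), C2′, C3′ (CHBr), C4′ (CMeCl), C5′, C6′. The retrosynthesis removes Br/Cl from C3′/C4′ (back to a C3′=C4′ alkene), then cuts the ring bonds C1′–C2′ (allyl–ketone) and C5′–C6′ (enolate–allyl bromide), then C2–CH3, the C2–C3 ring bond and the C1–C2 aldol bond.
2. Forward: an acyclic bromochloride aldehyde and a thioacetate unit are joined by an aldol reaction; the cyclopentane closes first (C2–C3), C2 is methylated and the thioester becomes a methyl ketone. The cyclohexane is closed last from this ketone and an isoprene-derived C5 unit (formal 4+2), then bromochlorinated.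
3. Enabling feature: in the six-membered ring the carbinol C1′ is homoallylic to the C3′=C4′ alkene that the vicinal Br/Cl pair masks, and para to the methyl-bearing C4′. This is a 4-methylcyclohex-3-en-1-ol, whose C1′–C2′ bond is that of a ketone allylation that can only close through the unsubstituted allyl terminus.
4. Stereochemistry: C4 (C–Br) from a catalytic enantioselective bromochlorination, kept through ionisation by bromine participation; C1 from a reagent-controlled Mukaiyama aldol; C2 by methylation anti to the OTBS and Br groups; C1′ by Felkin–Anh attack anti to C3; C3′/C4′ by anti addition with chloride delivered from the C1′ oxygen.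

Key step: step 11

Assumption: the enantiomer of each chiral promoter (Schiff-base ligand in step 1, diamine in step 4) is chosen to give the stated configuration; the thioester-bearing carbon of 10 is epimerisable and its configuration is erased in step 7.

**Step 1**
Reactants: 1 4-methylpent-3-en-1-ol
Product: 2 (3S)-3-bromo-4-chloro-4-methylpentan-1-ol
Conditions: NBS, ClTi(OiPr)3, chiral tridentate Schiff-base ligand (20 mol %), hexanes, −20 °C
Reagents that add atoms: N-bromosuccinimide O=C1CCC(=O)N1Br; chlorotitanium triisopropoxide CC(C)O[Ti](Cl)(OC(C)C)OC(C)C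
Why: Titanium-alkoxide-directed catalytic enantioselective bromochlorination of a homoallylic alcohol should add anti and Markovnikov (Br on C3, Cl on the tertiary carbon), with the ligand enantiomer setting C3 as S.

**Step 2**
Reactants: 2 (3S)-3-bromo-4-chloro-4-methylpentan-1-ol
Product: 3 (3S)-3-bromo-4-chloro-4-methylpentanal
Conditions: Dess–Martin periodinane, CH2Cl2, 0 → 20 °C
Reagents that add atoms: none
Why: Dess–Martin oxidation runs without base, so the β-bromo aldehyde should not lose HBr by E1cB and the C–Br centre is untouched.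

**Step 3**
Reactants: 4 S-ethyl ethanethioate
Product: 5 1-(ethylsulfanyl)-1-(trimethylsilyloxy)ethene
Conditions: LDA, TMSCl (in situ quench), THF, −78 °C
Reagents that add atoms: chlorotrimethylsilane C[Si](C)(C)Cl
Why: Kinetic enolisation of the thioester with immediate O-silylation gives the ketene silyl thioacetal needed for a base-free aldol.

**Step 4**
Reactants: 3 (3S)-3-bromo-4-chloro-4-methylpentanal + 5 1-(ethylsulfanyl)-1-(trimethylsilyloxy)ethene
Product: 7 S-ethyl (3S,5S)-5-bromo-6-chloro-3-hydroxy-6-methylheptanethioate, via trimethylsilyl ether 6 (not isolated)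
Conditions: Sn(OTf)2, chiral diamine 1-methyl-2-[(1-naphthylamino)methyl]pyrrolidine, nBu2Sn(OAc)2, CH2Cl2, −78 °C; then 1 M HCl, THF
Reagents that add atoms: none
Why: An asymmetric Mukaiyama aldol under chiral diamine–tin(II) triflate promotion is base-free, so the β-bromo aldehyde should survive, and the promoter rather than the remote C–Br centre should control the aldehyde face and set C3 as S.

**Step 5**
Reactants: 7 S-ethyl (3S,5S)-5-bromo-6-chloro-3-hydroxy-6-methylheptanethioate
Product: 8 S-ethyl (3S,5S)-5-bromo-3-[(tert-butyldimethylsilyl)oxy]-6-chloro-6-methylheptanethioate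
Conditions: TBSOTf, 2,6-lutidine, CH2Cl2, −78 °C
Reagents that add atoms: tert-butyldimethylsilyl trifluoromethanesulfonate CC(C)(C)[Si](C)(C)OS(=O)(=O)C(F)(F)F
Why: Silylation of the secondary alcohol lowers the nucleophilicity of this oxygen for step 6 and blocks retro-aldol and β-lactone pathways in the later enolate steps.

**Step 6**
Reactants: 8 S-ethyl (3S,5S)-5-bromo-3-[(tert-butyldimethylsilyl)oxy]-6-chloro-6-methylheptanethioate
Product: 10 S-ethyl (1R,3S,5R)-3-bromo-5-[(tert-butyldimethylsilyl)oxy]-2,2-dimethylcyclopentane-1-carbothioate, via ketene silyl thioacetal 9 (not isolated)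
Conditions: LDA, TMSCl (in situ quench), THF, −78 °C; then TiCl4, CH2Cl2, −78 → −40 °C
Reagents that add atoms: none
Why: In this Lewis-acid-mediated intramolecular SN1 α-tert-alkylation of a silyl ketene acetal, TiCl4 should ionise the tertiary chloride with anchimeric help from the vicinal bromine and the ketene acetal carbon should open the bromonium ion at its tertiary carbon (5-exo with respect to the ketene acetal), so the C–Br configuration is retained and Br and OTBS end up cis as fixed by the two stereocentres of 8.

**Step 7**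
Reactants: 10 S-ethyl (1R,3S,5R)-3-bromo-5-[(tert-butyldimethylsilyl)oxy]-2,2-dimethylcyclopentane-1-carbothioate
Product: 12 S-ethyl (1S,3S,5R)-3-bromo-5-[(tert-butyldimethylsilyl)oxy]-1,2,2-trimethylcyclopentane-1-carbothioate, via lithium enolate 11 (not isolated)
Conditions: LDA, THF–DMPU, −78 °C; then MeI, −78 → −40 °C
Reagents that add atoms: iodomethane CI
Why: In this enolate C-methylation, methyl iodide should enter the planar enolate anti to the adjacent OTBS group and the cis-1,3 bromine, which sets the quaternary carbon with the thioester cis to both.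

**Step 8**
Reactants: 12 S-ethyl (1S,3S,5R)-3-bromo-5-[(tert-butyldimethylsilyl)oxy]-1,2,2-trimethylcyclopentane-1-carbothioate
Product: 13 1-[(1S,3S,5R)-3-bromo-5-[(tert-butyldimethylsilyl)oxy]-1,2,2-trimethylcyclopentyl]ethan-1-one
Conditions: Me2CuLi, Et2O, −78 → −30 °C
Reagents that add atoms: lithium dimethylcuprate [Li+].C[Cu-]C
Why: Ketone synthesis from a thioester and a Gilman cuprate should stop at the ketone, because the cuprate displaces thiolate but does not add to the hindered ketone or attack the neopentyl secondary bromide.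

**Step 9**
Reactants: 14 2-methylbuta-1,3-diene (isoprene)
Product: 15 (2E)-4-bromo-3-methylbut-2-en-1-yl acetate
Conditions: NBS, AcOH, 20 °C
Reagents that add atoms: N-bromosuccinimide O=C1CCC(=O)N1Br; acetic acid CC(=O)O
Why: 1,4-Bromoacetoxylation of the diene (bromonium formation at the more substituted double bond, acetate capture at the far allylic terminus) should give the thermodynamically preferred (E)-1,4-adduct.

**Step 10**
Reactants: 13 1-[(1S,3S,5R)-3-bromo-5-[(tert-butyldimethylsilyl)oxy]-1,2,2-trimethylcyclopentyl]ethan-1-one + 15 (2E)-4-bromo-3-methylbut-2-en-1-yl acetate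
Product: 17 (2E)-6-[(1S,3S,5R)-3-bromo-5-[(tert-butyldimethylsilyl)oxy]-1,2,2-trimethylcyclopentyl]-3-methyl-6-oxohex-2-en-1-yl acetate, via lithium enolate 16 (not isolated)
Conditions: LiHMDS, THF, −78 °C; then 15, −78 → −20 °C
Reagents that add atoms: none
Why: The methyl ketone has only one enolisable side, and its kinetic lithium enolate should be alkylated by SN2 at the allylic bromide, which is far more reactive than the allylic acetate; this forms C5′–C6′.

**Step 11**
Reactants: 17 (2E)-6-[(1S,3S,5R)-3-bromo-5-[(tert-butyldimethylsilyl)oxy]-1,2,2-trimethylcyclopentyl]-3-methyl-6-oxohex-2-en-1-yl acetate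
Product: 19 (1R)-1-[(1S,3S,5R)-3-bromo-5-[(tert-butyldimethylsilyl)oxy]-1,2,2-trimethylcyclopentyl]-4-methylcyclohex-3-en-1-ol, via allylindium acetate iodide 18 (not isolated)
Conditions: Pd(PPh3)4 (5 mol %), InI (2 equiv), THF, 25–40 °C
Reagents that add atoms: none
Why: Pd(0) ionises the allylic acetate to a π-allylpalladium complex that InI reduces to an allylindium(III) species, which equilibrates by 1,3-metallotropy between its primary and tertiary σ-forms and between E and Z geometries; the tertiary form adds through its CH2 terminus to the ketone in a closed six-membered Zimmerman–Traxler array laid across a boat-shaped incipient ring (an SE2′ carbonyl allylation). The closest known reaction type is the umpoled Barbier-type allylation of ketones by allylic acetates or halides under Pd/In, Zn or Cr(II) mediation, including intramolecular cases. The cyclohexene closes in a 6-endo sense with respect to the allyl unit (both allyl termini end up in the ring), the only mode open to it, because bonding through the methyl-bearing carbon would give a cyclobutanol and the cis ring alkene can only come from the Z or tertiary allylmetal, so the E geometry of 17 is not a constraint. The new carbinol centre C1′ is set by Felkin–Anh control from the adjacent quaternary carbon: the nucleophile should approach anti to the CMe2 ring carbon (further shielded by the cis bromine), past the small methyl group, with the carbonyl oxygen turned towards the CH(OTBS) carbon, which gives the 1R carbinol. The step needs chemoselectivity for the allylic acetate over the neopentyl secondary bromide (inert to Pd(0)/PPh3 and InI), α- over γ-regioselectivity (secured by ring size) and facial selectivity (secured by the three very different substituents on the quaternary carbon).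

**Step 12**
Reactants: 19 (1R)-1-[(1S,3S,5R)-3-bromo-5-[(tert-butyldimethylsilyl)oxy]-1,2,2-trimethylcyclopentyl]-4-methylcyclohex-3-en-1-ol
Product: 20 (1R,2S,4S)-4-bromo-2-[(1R)-1-hydroxy-4-methylcyclohex-3-en-1-yl]-2,3,3-trimethylcyclopentan-1-ol
Conditions: HF·pyridine, THF, 0 → 20 °C
Reagents that add atoms: none
Why: Fluoride cleavage of the silyl ether under mildly acidic conditions should neither eliminate the secondary bromide nor ionise the tertiary alcohol.

**Step 13**
Reactants: 20 (1R,2S,4S)-4-bromo-2-[(1R)-1-hydroxy-4-methylcyclohex-3-en-1-yl]-2,3,3-trimethylcyclopentan-1-ol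
Product: 21 (1R,2S,4S)-4-bromo-2-[(1R,3S,4S)-3-bromo-4-chloro-1-hydroxy-4-methylcyclohexyl]-2,3,3-trimethylcyclopentan-1-ol
Conditions: NBS, ClTi(OiPr)3 (1.2 equiv), CH2Cl2–hexanes, −20 °C
Reagents that add atoms: N-bromosuccinimide O=C1CCC(=O)N1Br; chlorotitanium triisopropoxide CC(C)O[Ti](Cl)(OC(C)C)OC(C)C
Why: Proposed new method: the cis-1,3-diol should exchange onto titanium to give a six-membered titanium diolate whose Ti–Cl lies on the hydroxyl face of the cyclohexene; NBS forms the bromonium ion reversibly on either face, but only the bromonium anti to the C1′ oxygen can be opened at the tertiary C4′ by the tethered chloride, through a boat in which C1′ and C4′ are the prow atoms, giving anti addition with Cl cis to the C1′ hydroxyl and Br on C3′ cis to the cyclopentyl group (the isomer that untethered chloride, following diaxial Fürst–Plattner opening, would not give); the closest known reaction type is the titanium-alkoxide-directed bromochlorination of allylic and homoallylic alcohols with NBS and ClTi(OiPr)3.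

**Compound list**

1 | 4-methylpent-3-en-1-ol | CC(C)=CCCO | starting material
2 | (3S)-3-bromo-4-chloro-4-methylpentan-1-ol | OCC[C@H](Br)C(C)(C)Cl | intermediate
3 | (3S)-3-bromo-4-chloro-4-methylpentanal | O=CC[C@H](Br)C(C)(C)Cl | intermediate
4 | S-ethyl ethanethioate | CC(=O)SCC | starting material
5 | 1-(ethylsulfanyl)-1-(trimethylsilyloxy)ethene | C=C(SCC)O[Si](C)(C)C | intermediate
6 | S-ethyl (3S,5S)-5-bromo-6-chloro-6-methyl-3-[(trimethylsilyl)oxy]heptanethioate | CCSC(=O)C[C@H](O[Si](C)(C)C)C[C@H](Br)C(C)(C)Cl | intermediate (not isolated)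
7 | S-ethyl (3S,5S)-5-bromo-6-chloro-3-hydroxy-6-methylheptanethioate | CCSC(=O)C[C@H](O)C[C@H](Br)C(C)(C)Cl | intermediate
8 | S-ethyl (3S,5S)-5-bromo-3-[(tert-butyldimethylsilyl)oxy]-6-chloro-6-methylheptanethioate | CCSC(=O)C[C@H](O[Si](C)(C)C(C)(C)C)C[C@H](Br)C(C)(C)Cl | intermediate
9 | O-trimethylsilyl S-ethyl ketene thioacetal of 8 (both stereocentres as in 8) | CCSC(O[Si](C)(C)C)=C[C@H](O[Si](C)(C)C(C)(C)C)C[C@H](Br)C(C)(C)Cl | intermediate (not isolated)
10 | S-ethyl (1R,3S,5R)-3-bromo-5-[(tert-butyldimethylsilyl)oxy]-2,2-dimethylcyclopentane-1-carbothioate (Br and OTBS cis, thioester trans to OTBS) | CC1(C)[C@@H](Br)C[C@@H](O[Si](C)(C)C(C)(C)C)[C@@H]1C(=O)SCC | intermediate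
11 | lithium enolate of 10 | CC1(C)[C@@H](Br)C[C@@H](O[Si](C)(C)C(C)(C)C)C1=C([O-])SCC.[Li+] | intermediate (not isolated)
12 | S-ethyl (1S,3S,5R)-3-bromo-5-[(tert-butyldimethylsilyl)oxy]-1,2,2-trimethylcyclopentane-1-carbothioate (thioester, OTBS and Br all cis) | CC1(C)[C@@H](Br)C[C@@H](O[Si](C)(C)C(C)(C)C)[C@@]1(C)C(=O)SCC | intermediate
13 | 1-[(1S,3S,5R)-3-bromo-5-[(tert-butyldimethylsilyl)oxy]-1,2,2-trimethylcyclopentyl]ethan-1-one | CC1(C)[C@@H](Br)C[C@@H](O[Si](C)(C)C(C)(C)C)[C@@]1(C)C(C)=O | intermediate
14 | 2-methylbuta-1,3-diene (isoprene) | C=CC(C)=C | starting material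
15 | (2E)-4-bromo-3-methylbut-2-en-1-yl acetate | CC(=O)OC/C=C(\C)CBr | intermediate
16 | lithium enolate of 13 | CC1(C)[C@@H](Br)C[C@@H](O[Si](C)(C)C(C)(C)C)[C@@]1(C)C(=C)[O-].[Li+] | intermediate (not isolated)
17 | (2E)-6-[(1S,3S,5R)-3-bromo-5-[(tert-butyldimethylsilyl)oxy]-1,2,2-trimethylcyclopentyl]-3-methyl-6-oxohex-2-en-1-yl acetate | CC1(C)[C@@H](Br)C[C@@H](O[Si](C)(C)C(C)(C)C)[C@@]1(C)C(=O)CC/C(C)=C/COC(C)=O | intermediate
18 | allylindium(III) acetate iodide from 17 (In on the former CH2OAc carbon, in equilibrium with its tertiary allylic isomer) | CC1(C)[C@@H](Br)C[C@@H](O[Si](C)(C)C(C)(C)C)[C@@]1(C)C(=O)CCC(C)=CC[In](I)OC(C)=O | intermediate (not isolated)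
19 | (1R)-1-[(1S,3S,5R)-3-bromo-5-[(tert-butyldimethylsilyl)oxy]-1,2,2-trimethylcyclopentyl]-4-methylcyclohex-3-en-1-ol | CC1(C)[C@@H](Br)C[C@@H](O[Si](C)(C)C(C)(C)C)[C@@]1(C)[C@@]1(O)CCC(C)=CC1 | intermediate
20 | (1R,2S,4S)-4-bromo-2-[(1R)-1-hydroxy-4-methylcyclohex-3-en-1-yl]-2,3,3-trimethylcyclopentan-1-ol | CC1(C)[C@@H](Br)C[C@@H](O)[C@@]1(C)[C@@]1(O)CCC(C)=CC1 | intermediate
21 | (1R,2S,4S)-4-bromo-2-[(1R,3S,4S)-3-bromo-4-chloro-1-hydroxy-4-methylcyclohexyl]-2,3,3-trimethylcyclopentan-1-ol | CC1(C)[C@@H](Br)C[C@@H](O)[C@@]1(C)[C@@]1(O)CC[C@](C)(Cl)[C@@H](Br)C1 | target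

**Step count**

Total steps: 13. Longest linear sequence: 11 steps (steps 1, 2, 4, 5, 6, 7, 8, 10, 11, 12, 13); steps 3 and 9 each make one reagent.

**Steps most likely to fail, with fallbacks**

Step 13 (Proposed new method). The chloride may not be delivered from titanium: the tertiary hydroxyl may attack the bromonium ion transannularly, or untethered chloride may open the other bromonium diastereomer in the diaxial sense and give the 3′,4′-diastereomer. The fallback uses known reaction types and makes the transannular oxygen participation the planned path. It sets out from 19, whose secondary hydroxyl is still silylated: NBS in CH2Cl2 at 0 °C should give, by bromoetherification of the cyclohex-3-enol, the 2-endo-bromo-1-methyl-7-oxabicyclo[2.2.1]heptane bromo ether F1. BCl3 in CH2Cl2 at −78 °C should then cleave the tertiary C4′–O bond with anchimeric help from the anti bromine, so chloride returns to C4′ on the oxygen face and gives the silyl ether of the target F2. HF·pyridine removes the silyl group and the route is rejoined at 21.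

Step 6. The bromonium ion or tertiary cation may be captured by the silyl ether oxygen (tetrahydrofuran formation) or lose a proton to an isopropenyl bromide, or the ketene acetal may be protodesilylated before C–C bond formation. The fallback ties the competing oxygen and the carboxyl carbon into a temporary ring. It sets out from 7: LiOH/H2O2 gives the hydroxy acid F3, and paraformaldehyde with BF3·OEt2 gives the 1,3-dioxan-4-one F4, in which the oxygen lone pair is part of an acylal. LDA/TMSCl gives its silyl ketene acetal F5, and TiCl4 should close the cyclopentane to the cis-fused bicyclic dioxanone F6. Me2AlSEt opens F6, with loss of formaldehyde, to the cis hydroxy thioester F7, and TBSOTf gives the silyl ether F8 (the C1 epimer of 10). Deprotonation of F8 gives the same enolate 11, so the route is rejoined at 11 and continues to 12.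

Step 11. The π-allylpalladium intermediate may lose a β-hydrogen to give a 1,3-diene, the allylindium may add too slowly to the hindered ketone, or the facial selectivity may be poor. The fallback separates C–C bond formation at the carbinol from ring closure. It sets out from 13: LiHMDS and 3-bromo-2-methylprop-1-ene give the methallylated ketone F9. Allylmagnesium bromide with CeCl3 at −78 °C should add in the same Felkin–Anh sense to give the diene carbinol F10. Ring-closing metathesis with the second-generation Grubbs catalyst in CH2Cl2 at 40 °C then closes the trisubstituted cyclohexene and the route is rejoined at 19.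

**Further compounds**

F1 | step 13 | tert-butyldimethylsilyl ether of the bromo ether: 2-endo-bromo-1-methyl-7-oxabicyclo[2.2.1]heptan-4-yl group on C2 of the (1R,2S,4S)-4-bromo-2,3,3-trimethylcyclopentan-1-ol unit, oxygen bridge from the former C1′ hydroxyl to C4′, bromine anti to the bridge | CC1(C)[C@@H](Br)C[C@@H](O[Si](C)(C)C(C)(C)C)[C@@]1(C)[C@]12CC[C@](C)(O1)[C@@H](Br)C2
F2 | step 13 | (1R,3S,4S)-3-bromo-1-[(1S,3S,5R)-3-bromo-5-[(tert-butyldimethylsilyl)oxy]-1,2,2-trimethylcyclopentyl]-4-chloro-4-methylcyclohexan-1-ol | CC1(C)[C@@H](Br)C[C@@H](O[Si](C)(C)C(C)(C)C)[C@@]1(C)[C@@]1(O)CC[C@](C)(Cl)[C@@H](Br)C1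
F3 | step 6 | (3S,5S)-5-bromo-6-chloro-3-hydroxy-6-methylheptanoic acid | OC(=O)C[C@H](O)C[C@H](Br)C(C)(C)Cl
F4 | step 6 | (6S)-6-[(2S)-2-bromo-3-chloro-3-methylbutyl]-1,3-dioxan-4-one | O=C1C[C@@H](C[C@H](Br)C(C)(C)Cl)OCO1
F5 | step 6 | 4-(trimethylsilyloxy)-6H-1,3-dioxine silyl ketene acetal of F4 (stereocentres as in F4) | C[Si](C)(C)OC1=C[C@@H](C[C@H](Br)C(C)(C)Cl)OCO1
F6 | step 6 | (4aS,6S,7aR)-6-bromo-5,5-dimethyltetrahydro-4H-cyclopenta[d][1,3]dioxin-4-one (cis-fused) | CC1(C)[C@@H](Br)C[C@H]2OCOC(=O)[C@@H]12
F7 | step 6 | S-ethyl (1S,3S,5R)-3-bromo-5-hydroxy-2,2-dimethylcyclopentane-1-carbothioate | CC1(C)[C@@H](Br)C[C@@H](O)[C@H]1C(=O)SCC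
F8 | step 6 | S-ethyl (1S,3S,5R)-3-bromo-5-[(tert-butyldimethylsilyl)oxy]-2,2-dimethylcyclopentane-1-carbothioate | CC1(C)[C@@H](Br)C[C@@H](O[Si](C)(C)C(C)(C)C)[C@H]1C(=O)SCC
F9 | step 11 | 1-[(1S,3S,5R)-3-bromo-5-[(tert-butyldimethylsilyl)oxy]-1,2,2-trimethylcyclopentyl]-5-methylhex-5-en-1-one | CC1(C)[C@@H](Br)C[C@@H](O[Si](C)(C)C(C)(C)C)[C@@]1(C)C(=O)CCC(C)=C
F10 | step 11 | (4R)-4-[(1S,3S,5R)-3-bromo-5-[(tert-butyldimethylsilyl)oxy]-1,2,2-trimethylcyclopentyl]-7-methylocta-1,7-dien-4-ol | CC1(C)[C@@H](Br)C[C@@H](O[Si](C)(C)C(C)(C)C)[C@@]1(C)[C@](O)(CC=C)CCC(C)=C
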